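**Retrosynthetic overview**
1. Numbering (longipinane): C1 ketone, C2=C3 enone, C4/C11 bridgeheads and C5/C10 bridges of the cyclobutane, C6–C9 the rest of the seven-membered ring. The angelate (on C6–CH2O) goes on last; the enone comes from isomerisation of a 3-methylidene ketone.
2. Key disconnection, C1–C2 and C5–C11 together: in bicyclo[4.2.1]nonanone 25 the 2-(silylmethyl)allyl group on C4 allylates the C1 ketone (Hosomi–Sakurai), then C5 shifts from C1 to C11 with loss of the C11 mesylate (cyclopentanone → cyclobutane, five-membered carbinol ring → six-membered ketone).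
3. Enabling feature: in 25 the C1 carbonyl sits in a cyclopentanone (C5–C1–C11–C10–C4) between the bridge carbon C5 and C11–OMs, with the C4 arm over the same face as the mesylate; allylation gives a 1-alkoxynorbornane whose C1–C5 bond is antiperiplanar to C11–OMs.
4. 25 from cyclopentenone 12: Cu-catalysed conjugate addition (C4 arm), Ireland–Claisen from the C11 oxygen (C5–C6 bond, quaternary C6), Rubottom oxidation (C11–O), intramolecular aldol (C7–C8), Evans–Tishchenko (C9, acetate).
5. 12 from 2-methylcyclopentane-1,3-dione by alkynylation and enzymatic desymmetrisation. Ring order: cyclopentane (from the dione) → seven-membered ring (step 14) → cyclobutane and cyclohexenone together (step 19).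

Key step: step 19

Remark: a ketoreductase giving the (2S,3S) hydroxy ketone 7 (the sense shown by baker's yeast with 2-allyl- and 2-propargyl-2-methylcyclopentane-1,3-diones) is assumed to be found by screening.

Step 1
Reactants: 1 methyl (R)-3-hydroxy-2-methylpropanoate
Product: 2 methyl (R)-3-(tert-butyldiphenylsilyloxy)-2-methylpropanoate
Conditions: t-BuPh2SiCl, imidazole, DMF, 23 °C
Reagents that add atoms: tert-butyl(chloro)diphenylsilane, CC(C)(C)[Si](Cl)(c1ccccc1)c1ccccc1
Why: Imidazole-mediated silylation of the primary alcohol, which leaves the stereocentre untouched (it is erased in step 11).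

Step 2
Reactants: 2 methyl (R)-3-(tert-butyldiphenylsilyloxy)-2-methylpropanoate
Product: 3 (R)-3-(tert-butyldiphenylsilyloxy)-2-methylpropanoic acid
Conditions: LiOH, THF/H2O, 23 °C; then 1 M HCl
Reagents that add atoms: lithium hydroxide, [Li+].[OH-]
Why: Saponification of the methyl ester; any epimerisation is without consequence because this centre becomes an enolate carbon in step 11.

Step 3
Reactants: 4 2-methylcyclopentane-1,3-dione; 5 1-[(trimethylsilyl)ethynyl]-1,2-benziodoxol-3(1H)-one (TMS-EBX)
Product: 6 2-ethynyl-2-methylcyclopentane-1,3-dione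
Conditions: Bu4NF, THF, −78 → 23 °C
Reagents that add atoms: none
Why: Electrophilic α-alkynylation of the 1,3-dione enolate with an ethynylbenziodoxolone (fluoride unmasks the reagent) creates the prochiral quaternary carbon, the future C10.

Step 4
Reactants: 6 2-ethynyl-2-methylcyclopentane-1,3-dione
Product: 7 (2S,3S)-2-ethynyl-3-hydroxy-2-methylcyclopentan-1-one
Conditions: ketoreductase (from a screening panel), NADP+ (cat.), i-PrOH, phosphate buffer pH 7, 30 °C
Reagents that add atoms: none
Why: Enzymatic desymmetrising reduction of one enantiotopic carbonyl should set the quaternary C10 and the carbinol C11 together (hydroxyl cis to ethynyl), as in the enzymatic reductions of 2-alkyl-2-methylcyclopentane-1,3-diones.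

Step 5
Reactants: 7 (2S,3S)-2-ethynyl-3-hydroxy-2-methylcyclopentan-1-one; 3 (R)-3-(tert-butyldiphenylsilyloxy)-2-methylpropanoic acid
Product: 8 (1S,2S)-2-ethynyl-2-methyl-3-oxocyclopentyl (R)-3-(tert-butyldiphenylsilyloxy)-2-methylpropanoate
Conditions: DCC, DMAP (cat.), CH2Cl2, 23 °C
Reagents that add atoms: none
Why: Steglich esterification of the hindered secondary alcohol, with no stereocentre of the ring involved.

Step 6
Reactants: 8 keto ester
Product: 9 hydroxy ester (8 with the ring ketone reduced, both carbinol epimers)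
Conditions: NaBH4, MeOH, 0 °C
Reagents that add atoms: none
Why: Chemoselective borohydride reduction of the ketone beside the ester; the new carbinol centre is removed in step 7, so its configuration does not matter.

Step 7
Reactants: 9 hydroxy ester
Product: 10 (1S,2S)-2-ethynyl-2-methylcyclopent-3-en-1-yl (R)-3-(tert-butyldiphenylsilyloxy)-2-methylpropanoate
Conditions: Burgess reagent, toluene, 60 °C
Reagents that add atoms: none
Why: Burgess syn-dehydration can only run toward the CH2 group because the other neighbour is quaternary, giving the C4=C5 alkene.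

Step 8
Reactants: 10 cyclopentenyl ester
Product: 11 (1R,5S)-5-ethynyl-5-methyl-2-oxocyclopent-3-en-1-yl (R)-3-(tert-butyldiphenylsilyloxy)-2-methylpropanoate
Conditions: Rh2(cap)4 (1 mol %, cap = caprolactamate), t-BuOOH, K2CO3 (cat.), CH2Cl2, 23 °C
Reagents that add atoms: tert-butyl hydroperoxide, CC(C)(C)OO
Why: Dirhodium-caprolactamate-catalysed allylic oxidation should convert the only allylic CH2 (the future C1) into the enone carbonyl.

Step 9
Reactants: 11 ethynyl enone
Product: 12 (1R,5R)-5-acetyl-5-methyl-2-oxocyclopent-3-en-1-yl (R)-3-(tert-butyldiphenylsilyloxy)-2-methylpropanoate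
Conditions: Ph3PAuNTf2 (2 mol %), H2O, 1,4-dioxane, 60 °C
Reagents that add atoms: water, O
Why: Gold-catalysed Markovnikov hydration of the terminal alkyne gives the methyl ketone (C9 and C8).

Step 10
Reactants: 12 acetyl enone; 13 (2-bromoallyl)trimethylsilane
Product: 14 silyl enol ether carrying the allylsilane arm on C4 (ester oxygen and acetyl cis, arm trans to both)
Conditions: 13, Mg, THF; then CuBr·SMe2 (20 mol %), Et3SiCl, DMPU, THF, −78 °C
Reagents that add atoms: chlorotriethylsilane, CC[Si](Cl)(CC)CC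
Why: Copper-catalysed conjugate addition of the 2-(silylmethyl)vinyl Grignard reagent with in situ silylation gives the regiodefined C1=C5 silyl enol ether, the nucleophile adding to C4 anti to the cis-disposed acetyl and acyloxy groups.

Step 11
Reactants: 14 silyl enol ether
Product: 17 neopentyl alcohol with the new C5–C6 bond and quaternary C6, via ketene silyl acetal 15 (not isolated), via trimethylsilyl ester 16 (not isolated)
Conditions: LiN(i-Pr)2 (2.4 equiv), Me3SiCl, THF/DMPU, −78 → 40 °C; evaporation; LiAlH4, Et2O, 0 °C; aq. NaOH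
Reagents that add atoms: none
Why: Ireland–Claisen rearrangement of the (Z)-ketene silyl acetal through a boat-like transition state (the chair would push OSiMe3 under the ring) should transfer the C11–O configuration suprafacially to C5, set the quaternary C6 and move the enol ether to C1=C11, after which LiAlH4 reduces the silyl ester while both ketones stay masked as enol ethers.

Step 12
Reactants: 17 neopentyl alcohol
Product: 18 neopentyl aldehyde (C7) with the C1=C11 triethylsilyl enol ether
Conditions: Dess–Martin periodinane, NaHCO3, CH2Cl2, 0 °C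
Reagents that add atoms: none
Why: Dess–Martin oxidation of the primary alcohol gives the non-enolisable aldehyde, and the buffered conditions should spare the silyl enol ether.

Step 13
Reactants: 18 aldehyde
Product: 19 α-triethylsilyloxy keto aldehyde (silyloxy on C11 cis to the ring methyl and the arm)
Conditions: mCPBA (1.05 equiv), CH2Cl2, −40 °C
Reagents that add atoms: 3-chloroperbenzoic acid, O=C(OO)c1cccc(Cl)c1
Why: Rubottom oxidation: the peracid should epoxidise the enol ether on the face opposite to the C5 quaternary substituent and the C10 acetyl group, and 1,4-silyl migration then gives the C11 silyloxy ketone with C11 set.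

Step 14
Reactants: 19 α-silyloxy keto aldehyde
Product: 20 bicyclo[4.2.1]nonane β-hydroxy ketone (C7 carbinol, C9 ketone)
Conditions: LiN(SiMe3)2 (1.05 equiv), THF, −78 °C; AcOH
Reagents that add atoms: none
Why: Intramolecular aldol addition of the kinetic methyl-ketone enolate (C8) to the neopentyl aldehyde (C7) closes the seven-membered ring, C7 being set in the lithium-chelated transition state with the carbinol oxygen turned away from the C6 silyloxymethyl branch.

Step 15
Reactants: 20 bicyclic β-hydroxy ketone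
Product: 21 C7 acetate with free C9 alcohol (1,3-anti)
Conditions: SmI2 (30 mol %), CH3CHO, THF, −10 °C
Reagents that add atoms: acetaldehyde, CC=O
Why: Evans–Tishchenko reaction with acetaldehyde delivers hydride intramolecularly from the C7 oxygen side to the C9 ketone, giving the 1,3-anti alcohol at C9 and leaving the acetate on C7.

Step 16
Reactants: 21 hydroxy acetate; 22 3-methylbut-2-enoyl chloride
Product: 23 C9 senecioate
Conditions: pyridine, DMAP (cat.), CH2Cl2, 0 → 23 °C
Reagents that add atoms: none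
Why: Acylation of the hindered C9 alcohol with the acid chloride, pyridine being used instead of Et3N to avoid deconjugation through the vinylketene.

Step 17
Reactants: 23 senecioate
Product: 24 α-hydroxy ketone (free C11 hydroxyl)
Conditions: HF·pyridine, pyridine, THF, 0 °C
Reagents that add atoms: none
Why: Buffered HF·pyridine should remove the triethylsilyl ether selectively beside the tert-butyldiphenylsilyl ether and the allylsilane.

Step 18
Reactants: 24 α-hydroxy ketone
Product: 25 C11 mesylate
Conditions: MsCl, Et3N, CH2Cl2, −20 °C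
Reagents that add atoms: methanesulfonyl chloride, CS(=O)(=O)Cl
Why: Sulfene-type mesylation of the hindered α-hydroxy ketone forms only the O–S bond, so the C11 configuration is retained.

Step 19
Reactants: 25 C11 mesylate
Product: 27 tricyclic 3-methylidene ketone (longipinan-1-one core), via bridgehead aluminium alkoxide 26 (not isolated)
Conditions: EtAlCl2 (3 equiv), CH2Cl2, −78 → 0 °C; aq. NaHCO3
Reagents that add atoms: none
Why: Proposed new method: EtAlCl2 activates the C1 ketone of 25, the 2-(silylmethyl)allyl group on C4 adds through its terminal carbon (C2) from the face it already occupies and loses Me3SiCl (intramolecular Hosomi–Sakurai reaction), giving the bridgehead chloroaluminium alkoxide 26 of a 1-oxynorbornane; in 26 the C1–C5 bond is antiperiplanar to C11–OMs, so C5 shifts from C1 to C11 with loss of mesylate while C1 becomes the ketone (semipinacol shift). The closest known reaction types are the intramolecular Sakurai allylation of ketones by 2-(silylmethyl)allyl groups, the organoaluminium-promoted 1,2-shift of α-sulfonyloxy carbinols (Tsuchihashi–Suzuki) and the Tiffeneau ring contraction of α-halo ketone/organometal adducts; new is their union on a bridged cyclopentanone with contraction to a cyclobutane. The carbinol ring of 26 closes 5-exo-trig at the carbonyl (allylsilane π bond inside the ring); the six-membered C1–C2–C3–C4–C5–C11 ring then arises by one-carbon expansion of that ring and the cyclobutane C4–C5–C11–C10 by contraction of the cyclopentanone, both in the same 1,2-shift. C11 is inverted by backside attack of the migrating C1–C5 bond and C5 migrates with retention, so both follow from the C11 configuration set in step 13, while C4 and C10 are untouched. The step needs migration of C5 rather than of the C2 methylene, which the arm-side (endo) mesylate secures, and allylation before any loss of mesylate, which the low temperature and the non-ionising α-keto position secure; ketone formation and sulfonate loss pay for the added ring strain.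

Step 20
Reactants: 27 3-methylidene ketone
Product: 28 longipin-2-en-1-one silyl ether
Conditions: DBU (0.2 equiv), CH2Cl2, 23 °C
Reagents that add atoms: none
Why: Base-mediated isomerisation of the β,γ-unsaturated exocyclic alkene (deprotonation at C2, γ-protonation) should give the thermodynamically favoured conjugated endocyclic enone.

Step 21
Reactants: 28 enone silyl ether
Product: 29 primary alcohol
Conditions: HF·pyridine, THF, 23 °C
Reagents that add atoms: none
Why: Fluoride cleavage of the silyl ether under acidic conditions, so that the C7 acetate does not migrate to the freed primary alcohol.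

Step 22
Reactants: 29 primary alcohol; 30 angelic acid, (Z)-2-methylbut-2-enoic acid
Product: 31 target CNP0179010.1
Conditions: 30, 2,4,6-Cl3C6H2COCl, Et3N, toluene, 23 °C; then 29, 80 °C
Reagents that add atoms: none
Why: Yamaguchi-type esterification through the 2,4,6-trichlorobenzoyl mixed anhydride without DMAP, conditions under which angelates keep the (Z) geometry.

**Compound list**
1 | methyl (R)-3-hydroxy-2-methylpropanoate (Roche ester) | C[C@H](CO)C(=O)OC | starting material
2 | methyl (R)-3-(tert-butyldiphenylsilyloxy)-2-methylpropanoate | C[C@H](CO[Si](c1ccccc1)(c1ccccc1)C(C)(C)C)C(=O)OC | intermediate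
3 | (R)-3-(tert-butyldiphenylsilyloxy)-2-methylpropanoic acid | C[C@H](CO[Si](c1ccccc1)(c1ccccc1)C(C)(C)C)C(=O)O | intermediate
4 | 2-methylcyclopentane-1,3-dione | CC1C(=O)CCC1=O | starting material
5 | 1-[(trimethylsilyl)ethynyl]-1,2-benziodoxol-3(1H)-one (TMS-EBX) | C[Si](C)(C)C#CI1OC(=O)c2ccccc12 | starting material
6 | 2-ethynyl-2-methylcyclopentane-1,3-dione | O=C1CCC(=O)C1(C)C#C | intermediate
7 | (2S,3S)-2-ethynyl-3-hydroxy-2-methylcyclopentan-1-one | O[C@H]1CCC(=O)[C@@]1(C)C#C | intermediate
8 | (1S,2S)-2-ethynyl-2-methyl-3-oxocyclopentyl (R)-3-(tert-butyldiphenylsilyloxy)-2-methylpropanoate | CC(C)(C)[Si](c5ccccc5)(c6ccccc6)OC[C@@H](C)C(=O)O[C@H]1CCC(=O)[C@@]1(C)C#C | intermediate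
9 | 2-ethynyl-3-hydroxy-2-methylcyclopentyl ester (8 with the ketone reduced; both carbinol epimers) | CC(C)(C)[Si](c5ccccc5)(c6ccccc6)OC[C@@H](C)C(=O)O[C@H]1CCC(O)[C@@]1(C)C#C | intermediate
10 | (1S,2S)-2-ethynyl-2-methylcyclopent-3-en-1-yl (R)-3-(tert-butyldiphenylsilyloxy)-2-methylpropanoate | CC(C)(C)[Si](c5ccccc5)(c6ccccc6)OC[C@@H](C)C(=O)O[C@H]1CC=C[C@@]1(C)C#C | intermediate
11 | (1R,5S)-5-ethynyl-5-methyl-2-oxocyclopent-3-en-1-yl (R)-3-(tert-butyldiphenylsilyloxy)-2-methylpropanoate | CC(C)(C)[Si](c5ccccc5)(c6ccccc6)OC[C@@H](C)C(=O)O[C@H]1C(=O)C=C[C@@]1(C)C#C | intermediate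
12 | (1R,5R)-5-acetyl-5-methyl-2-oxocyclopent-3-en-1-yl (R)-3-(tert-butyldiphenylsilyloxy)-2-methylpropanoate | CC(C)(C)[Si](c5ccccc5)(c6ccccc6)OC[C@@H](C)C(=O)O[C@H]1C(=O)C=C[C@@]1(C)C(C)=O | intermediate
13 | (2-bromoallyl)trimethylsilane | C=C(Br)C[Si](C)(C)C | starting material
14 | 5-acetyl-5-methyl-2-(triethylsilyloxy)-4-[3-(trimethylsilyl)prop-1-en-2-yl]cyclopent-2-en-1-yl (R)-3-(tert-butyldiphenylsilyloxy)-2-methylpropanoate (ester oxygen cis to acetyl, arm trans to both) | CC(C)(C)[Si](c5ccccc5)(c6ccccc6)OC[C@@H](C)C(=O)O[C@H]1C(O[Si](CC)(CC)CC)=C[C@H](C(=C)C[Si](C)(C)C)[C@@]1(C)C(C)=O | intermediate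
15 | (Z)-ketene trimethylsilyl acetal of 14, acetyl group as its trimethylsilyl enol ether | CC(C)(C)[Si](c5ccccc5)(c6ccccc6)OC/C(C)=C(\O[Si](C)(C)C)O[C@H]1C(O[Si](CC)(CC)CC)=C[C@H](C(=C)C[Si](C)(C)C)[C@@]1(C)C(=C)O[Si](C)(C)C | intermediate
16 | trimethylsilyl 3-(tert-butyldiphenylsilyloxy)-2-methyl-2-{4-methyl-2-(triethylsilyloxy)-4-[1-(trimethylsilyloxy)vinyl]-5-[3-(trimethylsilyl)prop-1-en-2-yl]cyclopent-2-en-1-yl}propanoate | CC(C)(C)[Si](c5ccccc5)(c6ccccc6)OC[C@@](C)(C(=O)O[Si](C)(C)C)[C@@H]1C(O[Si](CC)(CC)CC)=C[C@@](C)([C@H]1C(=C)C[Si](C)(C)C)C(=C)O[Si](C)(C)C | intermediate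
17 | 2-{4-acetyl-4-methyl-2-(triethylsilyloxy)-5-[3-(trimethylsilyl)prop-1-en-2-yl]cyclopent-2-en-1-yl}-3-(tert-butyldiphenylsilyloxy)-2-methylpropan-1-ol (side chain cis to acetyl, trans to the arm) | CC(C)(C)[Si](c5ccccc5)(c6ccccc6)OC[C@@](C)(CO)[C@@H]1C(O[Si](CC)(CC)CC)=C[C@@](C)([C@H]1C(=C)C[Si](C)(C)C)C(C)=O | intermediate
18 | the corresponding propanal of 17 | CC(C)(C)[Si](c5ccccc5)(c6ccccc6)OC[C@@](C)(C=O)[C@@H]1C(O[Si](CC)(CC)CC)=C[C@@](C)([C@H]1C(=C)C[Si](C)(C)C)C(C)=O | intermediate
19 | 2-{3-acetyl-3-methyl-5-oxo-4-(triethylsilyloxy)-2-[3-(trimethylsilyl)prop-1-en-2-yl]cyclopentyl}-3-(tert-butyldiphenylsilyloxy)-2-methylpropanal (silyloxy cis to ring methyl and arm) | CC(C)(C)[Si](c5ccccc5)(c6ccccc6)OC[C@@](C)(C=O)[C@@H]1C(=O)[C@@H](O[Si](CC)(CC)CC)[C@@](C)([C@H]1C(=C)C[Si](C)(C)C)C(C)=O | intermediate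
20 | 2-(tert-butyldiphenylsilyloxymethyl)-3-hydroxy-2,6-dimethyl-7-(triethylsilyloxy)-9-[3-(trimethylsilyl)prop-1-en-2-yl]bicyclo[4.2.1]nonane-5,8-dione | CC(C)(C)[Si](c5ccccc5)(c6ccccc6)OC[C@]1(C)[C@@H]2C(=O)[C@@H](O[Si](CC)(CC)CC)[C@@](C)([C@H]2C(=C)C[Si](C)(C)C)C(=O)C[C@H]1O | intermediate
21 | 2-(tert-butyldiphenylsilyloxymethyl)-5-hydroxy-2,6-dimethyl-8-oxo-7-(triethylsilyloxy)-9-[3-(trimethylsilyl)prop-1-en-2-yl]bicyclo[4.2.1]nonan-3-yl acetate | CC(C)(C)[Si](c5ccccc5)(c6ccccc6)OC[C@]1(C)[C@@H]2C(=O)[C@@H](O[Si](CC)(CC)CC)[C@@](C)([C@H]2C(=C)C[Si](C)(C)C)[C@H](O)C[C@H]1OC(C)=O | intermediate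
22 | 3-methylbut-2-enoyl chloride (senecioyl chloride) | CC(C)=CC(=O)Cl | starting material
23 | 3-acetoxy-bicyclo[4.2.1]nonan-5-yl 3-methylbut-2-enoate with the 7-triethylsilyloxy group (otherwise as 21) | CC(C)(C)[Si](c5ccccc5)(c6ccccc6)OC[C@]1(C)[C@@H]2C(=O)[C@@H](O[Si](CC)(CC)CC)[C@@](C)([C@H]2C(=C)C[Si](C)(C)C)[C@H](OC(=O)C=C(C)C)C[C@H]1OC(C)=O | intermediate
24 | 7-hydroxy analogue of 23 (α-hydroxy ketone) | CC(C)(C)[Si](c5ccccc5)(c6ccccc6)OC[C@]1(C)[C@@H]2C(=O)[C@@H](O)[C@@](C)([C@H]2C(=C)C[Si](C)(C)C)[C@H](OC(=O)C=C(C)C)C[C@H]1OC(C)=O | intermediate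
25 | 7-(methylsulfonyloxy) analogue of 23 (mesylate on the face of the C9 arm) | CC(C)(C)[Si](c5ccccc5)(c6ccccc6)OC[C@]1(C)[C@@H]2C(=O)[C@@H](OS(C)(=O)=O)[C@@](C)([C@H]2C(=C)C[Si](C)(C)C)[C@H](OC(=O)C=C(C)C)C[C@H]1OC(C)=O | intermediate
26 | chloro(ethyl)aluminium alkoxide of the tricyclic bridgehead carbinol (1-oxynorbornane with the endo mesylate) | CC(C)(C)[Si](c5ccccc5)(c6ccccc6)OC[C@]1(C)[C@@H]2[C@]3(O[Al](Cl)CC)[C@@H](OS(C)(=O)=O)[C@@](C)([C@H]2C(=C)C3)[C@H](OC(=O)C=C(C)C)C[C@H]1OC(C)=O | intermediate
27 | 7-acetoxy-6-(tert-butyldiphenylsilyloxymethyl)-3-methylidene-9-(3-methylbut-2-enoyloxy)longipinan-1-one (longipinane numbering) | CC(C)(C)[Si](c5ccccc5)(c6ccccc6)OC[C@]1(C)[C@@H]2[C@H]3C(=O)CC(=C)[C@@H]2[C@@]3(C)[C@H](OC(=O)C=C(C)C)C[C@H]1OC(C)=O | intermediate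
28 | 7-acetoxy-6-(tert-butyldiphenylsilyloxymethyl)-9-(3-methylbut-2-enoyloxy)longipin-2-en-1-one | CC(C)(C)[Si](c5ccccc5)(c6ccccc6)OC[C@]1(C)[C@@H]2[C@H]3C(=O)C=C(C)[C@@H]2[C@@]3(C)[C@H](OC(=O)C=C(C)C)C[C@H]1OC(C)=O | intermediate
29 | 7-acetoxy-6-(hydroxymethyl)-9-(3-methylbut-2-enoyloxy)longipin-2-en-1-one | OC[C@]1(C)[C@@H]2[C@H]3C(=O)C=C(C)[C@@H]2[C@@]3(C)[C@H](OC(=O)C=C(C)C)C[C@H]1OC(C)=O | intermediate
30 | angelic acid, (Z)-2-methylbut-2-enoic acid | C/C=C(/C)C(=O)O | starting material
31 | CNP0179010.1 | C/C=C(/C)C(=O)OC[C@]1(C)[C@@H]2[C@H]3C(=O)C=C(C)[C@@H]2[C@@]3(C)[C@H](OC(=O)C=C(C)C)C[C@H]1OC(C)=O | target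

**Step count and risks**
Total: 22 steps. Longest linear sequence: 20 steps (steps 3–22); steps 1–2 make acid 3, which joins at step 5.

Most likely to fail:

1. Step 19. After allylation the shift may not follow: the carbinol may revert or the allylsilane may be protodesilylated, or the C2 methylene may migrate instead of C5 if the mesylate ionises first. The fallback uses known chemistry and makes the two bonds separately, setting out from 24 and returning at 27. Dess–Martin oxidation of 24 gives the 7,8-dione F1. TsNHNH2 condenses at the less hindered carbonyl to the monotosylhydrazone F2, and Et3N eliminates sulfinate to the α-diazo ketone F3. Photochemical Wolff rearrangement in aqueous THF contracts the cyclopentanone to the cyclobutanecarboxylic acid F4 (either diazo regioisomer gives the same acid; the epimer with the carboxyl anti to the arm is equilibrated at the acid chloride stage). (COCl)2 gives the acid chloride F5, and TiCl4 at −78 °C closes the six-membered ring by intramolecular acylation of the allylsilane, giving 27.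

2. Step 14. The enolate may attack the ring ketone, the aldol may revert, or the aldehyde face may be poorly selected, giving the C7 epimer. The fallback sets C7 by catalyst control, setting out from 19 and returning at 20. Aldol condensation (piperidinium acetate, benzene, reflux) gives the bicyclic cycloheptenone F6. Copper-catalysed conjugate borylation (CuCl, NaOt-Bu, chiral bisphosphine, B2pin2, MeOH) gives the β-boryl ketone F7 with ligand-controlled facial selectivity, and NaBO3 oxidation (retention) gives 20.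

3. Step 4. Reduction may follow the intrinsic facial preference (hydride anti to the methyl group), giving the epimeric carbinol. The fallback accepts that preference, setting out from 6 and returning at 8. CBS reduction (2-methyl-CBS-oxazaborolidine, catecholborane, −78 °C) gives (2S,3R)-2-ethynyl-3-hydroxy-2-methylcyclopentan-1-one F8, and Mitsunobu esterification with acid 3 (PPh3, DIAD) inverts the carbinol to give 8.

Further compounds
F1 | step 19 | 7,8-dione from oxidation of 24 | CC(C)(C)[Si](c5ccccc5)(c6ccccc6)OC[C@]1(C)[C@@H]2C(=O)C(=O)[C@@](C)([C@H]2C(=C)C[Si](C)(C)C)[C@H](OC(=O)C=C(C)C)C[C@H]1OC(C)=O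
F2 | step 19 | monotosylhydrazone of F1 at the carbonyl next to C5 | CC(C)(C)[Si](c5ccccc5)(c6ccccc6)OC[C@]1(C)[C@@H]2C(=NNS(=O)(=O)c7ccc(C)cc7)C(=O)[C@@](C)([C@H]2C(=C)C[Si](C)(C)C)[C@H](OC(=O)C=C(C)C)C[C@H]1OC(C)=O
F3 | step 19 | α-diazo ketone | CC(C)(C)[Si](c5ccccc5)(c6ccccc6)OC[C@]1(C)[C@@H]2C(=[N+]=[N-])C(=O)[C@@](C)([C@H]2C(=C)C[Si](C)(C)C)[C@H](OC(=O)C=C(C)C)C[C@H]1OC(C)=O
F4 | step 19 | ring-contracted cyclobutanecarboxylic acid (carboxyl cis to the allylsilane arm) | CC(C)(C)[Si](c5ccccc5)(c6ccccc6)OC[C@]1(C)[C@@H]2[C@@H](C(=O)O)[C@@](C)([C@H]2C(=C)C[Si](C)(C)C)[C@H](OC(=O)C=C(C)C)C[C@H]1OC(C)=O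
F5 | step 19 | acid chloride of F4 | CC(C)(C)[Si](c5ccccc5)(c6ccccc6)OC[C@]1(C)[C@@H]2[C@@H](C(=O)Cl)[C@@](C)([C@H]2C(=C)C[Si](C)(C)C)[C@H](OC(=O)C=C(C)C)C[C@H]1OC(C)=O
F6 | step 14 | bicyclic cycloheptenone (C7=C8 enone) | CC(C)(C)[Si](c5ccccc5)(c6ccccc6)OC[C@]1(C)[C@@H]2C(=O)[C@@H](O[Si](CC)(CC)CC)[C@@](C)([C@H]2C(=C)C[Si](C)(C)C)C(=O)C=C1
F7 | step 14 | β-boryl ketone (pinacolboronate on C7) | CC(C)(C)[Si](c5ccccc5)(c6ccccc6)OC[C@]1(C)[C@@H]2C(=O)[C@@H](O[Si](CC)(CC)CC)[C@@](C)([C@H]2C(=C)C[Si](C)(C)C)C(=O)C[C@H]1B7OC(C)(C)C(C)(C)O7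
F8 | step 4 | (2S,3R)-2-ethynyl-3-hydroxy-2-methylcyclopentan-1-one | O[C@@H]1CCC(=O)[C@@]1(C)C#C
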